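**Retrosynthetic overview**

1. Locants follow the kaurane skeleton (C1 enone C=O, C5–C6 the CH–CH2OH unit, C7/C20 lactone C=O/CH2, C8 and C10 quaternary, C11–C12 the CH2–CH2 of ring C, C13 carbinol, C14 bridging CH2, C15 ketone, C16–C17 the CH–CH3). The C16 methyl comes from exo-face hydrogenation of a 16-methylene-15-ketone, and ring D from an aldol disconnection C16–C13 to an 8-acetyl ring C ketone.
2. Ring C is disconnected at C11–C12 as a retro ring enlargement: the six-membered C13 ketone (C8, C14, C13, C12, C11, C9) goes back to a methylenecyclopentane (C8, C14, C13, C11, C9) carrying C12 as exocyclic CH2 on C13. The enabling feature is that C13, the only oxygen-bearing carbon of ring C, lies between C12 and C14 and 1,3 to the quaternary C8, so an oxygen on C13 can push C11 from C13 onto C12.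
3. The methylenecyclopentane is the [3+2] adduct of palladium–trimethylenemethane with the C8=C9 bond of a 3-acetyl-5,6-dihydropyran-2-one. This sets C8 and C9 cis in one step and gives the 1,3 relation of the C13 oxygen to C8 that a Diels–Alder reaction cannot give.
4. The spirolactone comes from a 5,6-disubstituted 4,4-dimethylcyclohex-2-enone (ring A) by enolate alkenylation (quaternary C10) and lactonization; C5 is set by copper-catalysed asymmetric conjugate addition to 4,4-dimethylcyclohexa-2,5-dienone.
5. Order of ring formation: ring A (purchased carbocycle) → δ-lactone → five-membered carbocycle → ring C by enlargement → ring D by aldol.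

Key step: step 8

Remark on the chemistry: the ring A enone (C1=O, C2=C3) has no enolizable hydrogen (C4 and C10 are quaternary) and is therefore carried unprotected from compound 2 to the target; CIP descriptors change between some intermediates only because substituent priorities change.

**Step 1**
Reactants: 1 4,4-dimethylcyclohex-2-en-1-one
Product: 2 4,4-dimethylcyclohexa-2,5-dien-1-one
Conditions: DDQ, 1,4-dioxane, reflux
Reagents that add atoms: none
Why: Quinone (DDQ) dehydrogenation of the enone at C5–C6, the only site available because C4 is quaternary, should give the achiral cross-conjugated dienone; no stereocenter is formed.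

**Step 2**
Reactants: 2 4,4-dimethylcyclohexa-2,5-dien-1-one; 3 (chloromethyl)dimethyl(propan-2-yloxy)silane
Product: 5 (5S)-5-{[dimethyl(propan-2-yloxy)silyl]methyl}-4,4-dimethylcyclohex-2-en-1-one, via silylmethylmagnesium chloride 4 (not isolated)
Conditions: 3, Mg, Et2O, reflux; then 2, CuBr·SMe2 (5 mol %), 1-[2-(diphenylphosphino)ferrocenyl]ethyldicyclohexylphosphine (Josiphos, 6 mol %), tBuOMe, −78 °C; aq. NH4Cl
Reagents that add atoms: none
Why: Copper-catalysed asymmetric conjugate addition of a Grignard reagent, run as a desymmetrization of the achiral dienone: the chiral CuBr–diphosphine complex should select one of the two enantiotopic faces of a β-carbon, which sets C5 (S here; the ligand enantiomer is chosen for this sense), and the magnesium enolate formed shields the second enone from further addition.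

**Step 3**
Reactants: 5 (5S)-5-{[dimethyl(propan-2-yloxy)silyl]methyl}-4,4-dimethylcyclohex-2-en-1-one
Product: 6 (5S)-5-(hydroxymethyl)-4,4-dimethylcyclohex-2-en-1-one
Conditions: H2O2 (30 % aq.), KF, KHCO3, THF–MeOH, 0 °C → rt
Reagents that add atoms: hydrogen peroxide OO
Why: Tamao oxidation replaces the activated C–Si bond by C–OH through migration in a pentacoordinate silyl hydroperoxide, and the hindered enone (β-carbon next to quaternary C4) should survive the buffered peroxide; C5 is untouched.

**Step 4**
Reactants: 6 (5S)-5-(hydroxymethyl)-4,4-dimethylcyclohex-2-en-1-one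
Product: 7 (5S)-5-({[tert-butyl(diphenyl)silyl]oxy}methyl)-4,4-dimethylcyclohex-2-en-1-one
Conditions: tBuPh2SiCl, imidazole, DMF, rt
Reagents that add atoms: tert-butyl(chloro)diphenylsilane CC(C)(C)[Si](Cl)(c1ccccc1)c1ccccc1
Why: Standard silylation of the primary alcohol gives an acid-stable ether whose bulk on the C5 arm later helps to direct steps 6 and 7.

**Step 5**
Reactants: 7 (5S)-5-({[tert-butyl(diphenyl)silyl]oxy}methyl)-4,4-dimethylcyclohex-2-en-1-one
Product: 9 (5S,6R)-5-({[tert-butyl(diphenyl)silyl]oxy}methyl)-4,4-dimethyl-6-{[(triethylsilyl)oxy]methyl}cyclohex-2-en-1-one, via hydroxymethyl ketone 8 (not isolated)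
Conditions: LiN(iPr)2, THF, −78 °C; CH2O (monomeric, THF solution), −78 °C; then Et3SiCl, −78 → 0 °C
Reagents that add atoms: formaldehyde C=O; chlorotriethylsilane CC[Si](Cl)(CC)CC
Why: Kinetic α′-deprotonation (C6 is the only enolizable carbon), aldol addition to formaldehyde anti to the C5 substituent and in situ O-silylation install the future C20; the C6 configuration is erased in step 6 and does not matter.

**Step 6**
Reactants: 9 (5S,6R)-5-({[tert-butyl(diphenyl)silyl]oxy}methyl)-4,4-dimethyl-6-{[(triethylsilyl)oxy]methyl}cyclohex-2-en-1-one; 10 ethyl 2-(ethoxymethylidene)-3-oxobutanoate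
Product: 13 (6S,11R)-4-acetyl-11-({[tert-butyl(diphenyl)silyl]oxy}methyl)-10,10-dimethyl-2-oxaspiro[5.5]undeca-4,8-diene-3,7-dione, via alkenylated ketone 11 (not isolated), via hydroxy ester 12 (not isolated)
Conditions: LiN(iPr)2, THF, −78 °C; 10, −78 → −30 °C; then 1 M HCl, THF, rt; then TsOH (cat.), PhMe, 80 °C
Reagents that add atoms: none
Why: Addition–elimination of the tetrasubstituted lithium enolate to the ethoxymethylene β-keto ester (vinylogous acylation) should create the quaternary C10 with the electrophile entering anti to the pseudo-axial C5 CH2OSi group (A-1,2 strain), after which acid removes the triethylsilyl group and the freed C20 hydroxyl lactonizes onto the ethyl ester once the doubly activated alkene has equilibrated.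

**Step 7**
Reactants: 13 (6S,11R)-4-acetyl-11-({[tert-butyl(diphenyl)silyl]oxy}methyl)-10,10-dimethyl-2-oxaspiro[5.5]undeca-4,8-diene-3,7-dione; 14 2-[(trimethylsilyl)methyl]prop-2-en-1-yl acetate
Product: 15 (5R,8S,9S,10S)-methylenecyclopentane-fused spirolactone [ring C8–C14H2–C13(=C12H2)–C11H2–C9 cis-fused to the lactone; acetyl on C8; C6 silyl ether]
Conditions: Pd(OAc)2 (5 mol %), P(OiPr)3 (30 mol %), THF, reflux
Reagents that add atoms: none
Why: Palladium–trimethylenemethane [3+2] cycloaddition to a doubly activated alkene: the zwitterionic complex (η3-C4H6)Pd[P(OiPr)3]2 should add to C9 on the lactone face syn to the flat C1 carbonyl and anti to the bulky C5 arm, and the stabilized enolate then closes onto the π-allyl on the same face, so C9 (S) and quaternary C8 (S) are set cis with the acetyl group on the opposite face.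

**Step 8**
Reactants: 15 (5R,8S,9S,10S)-methylenecyclopentane-fused spirolactone
Product: 16 (5R,8S,9S,10S)-8-acetyl ring C ketone [ring C8–C14H2–C13(=O)–C12H2–C11H2–C9 cis-fused to the lactone; C6 silyl ether]
Conditions: Tl(NO3)3·3H2O (1.1 equiv), MeOH, −20 → 0 °C; then 1 M HCl, THF, rt
Reagents that add atoms: water O
Why: Trivalent thallium adds to the exocyclic CH2 (C12) in the Markovnikov sense while methanol captures the tertiary C13; loss of monovalent thallium from the weak C12–Tl bond is then assisted by the C13 oxygen, which pushes a ring bond onto C12 and ends as an oxocarbenium ion or ketal that acid hydrolyses to the C13 ketone. The closest known reaction type is the oxidative ring expansion of methylenecycloalkanes to the next higher cycloalkanones with Tl(NO3)3, a relative of the Tiffeneau–Demjanov and semipinacol rearrangements. Ring C (C8–C14–C13–C12–C11–C9) is closed by a 1,2-alkyl shift in which C11 migrates from C13 to C12, so the five-membered ring is enlarged by forming C11–C12 at the expense of C11–C13. No new stereocenter is formed: C8 and C9 are not involved and the migrating CH2 carries no stereochemistry, so the cis fusion from step 7 is kept. The selectivity needed is migration of C11 rather than C14; C14 is neopentylic and bonded to C8 with its two carbonyl groups, which should make it the more hindered and less electron-rich migrating group. The electron-poor ring A enone, the ketone and the lactone should not react with the electrophilic thallium salt on this time scale.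

**Step 9**
Reactants: 16 (5R,8S,9S,10S)-8-acetyl ring C ketone
Product: 17 (5R,8S,9S,10S,13S)-13-hydroxy-1,15-dioxo-17-nor-6,7-secokaur-2-en-7,20-olide 6-O-tert-butyldiphenylsilyl ether
Conditions: LiN(SiMe3)2 (1.1 equiv), THF, −78 → −40 °C; AcOH, −78 °C
Reagents that add atoms: none
Why: Intramolecular aldol addition of the methyl ketone enolate (C16) to the C13 ketone closes ring D as the bicyclo[3.2.1]octane; the acetyl group, axial on C8, can reach only the syn face of C13, which fixes C13 (S), dehydration is impossible at the bridgehead and the chelated lithium aldolate is the thermodynamic sink.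

**Step 10**
Reactants: 17 (5R,8S,9S,10S,13S)-13-hydroxy-1,15-dioxo-17-nor-6,7-secokaur-2-en-7,20-olide 6-O-tert-butyldiphenylsilyl ether
Product: 18 (5R,8S,9S,10S,13S)-13-hydroxy-1,15-dioxo-6,7-secokaura-2,16-dien-7,20-olide 6-O-tert-butyldiphenylsilyl ether
Conditions: (CH2O)n, PhNHMe·CF3CO2H, THF, reflux
Reagents that add atoms: paraformaldehyde (formaldehyde unit) C=O
Why: Mannich-type α-methylenation at C16, the only enolizable carbon left (C4, C8 and C10 are quaternary), gives the exocyclic enone and introduces C17; no stereocenter is formed.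

**Step 11**
Reactants: 18 (5R,8S,9S,10S,13S)-13-hydroxy-1,15-dioxo-6,7-secokaura-2,16-dien-7,20-olide 6-O-tert-butyldiphenylsilyl ether
Product: 19 (5R,8S,9S,10S,13S,16R)-13-hydroxy-1,15-dioxo-6,7-secokaur-2-en-7,20-olide 6-O-tert-butyldiphenylsilyl ether
Conditions: H2 (1 atm), RhCl(PPh3)3 (10 mol %), PhMe, rt
Reagents that add atoms: none
Why: Homogeneous hydrogenation with RhCl(PPh3)3 should reduce the unhindered 1,1-disubstituted exocyclic alkene and spare the cis-disubstituted ring A enone next to the gem-dimethyl carbon; hydrogen is delivered to C16 from the exo face (side of the one-carbon bridge C14, away from C11–C12), which places the methyl endo and sets C16 (R).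

**Step 12**
Reactants: 19 (5R,8S,9S,10S,13S,16R)-13-hydroxy-1,15-dioxo-6,7-secokaur-2-en-7,20-olide 6-O-tert-butyldiphenylsilyl ether
Product: 20 (5R,8S,9S,10S,13S,16R)-6,13-dihydroxy-1,15-dioxo-6,7-secokaur-2-en-7,20-olide (target)
Conditions: HF·pyridine, THF, 0 °C → rt
Reagents that add atoms: none
Why: Fluoride-mediated cleavage of the primary silyl ether under non-basic conditions frees the C6 alcohol without retro-aldol opening of ring D or epimerization at C16.

**Compound list**

1 | 4,4-dimethylcyclohex-2-en-1-one | CC1(C)CCC(=O)C=C1 | starting material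
2 | 4,4-dimethylcyclohexa-2,5-dien-1-one | CC1(C)C=CC(=O)C=C1 | intermediate
3 | (chloromethyl)dimethyl(propan-2-yloxy)silane | C[Si](C)(CCl)OC(C)C | starting material
4 | {[dimethyl(propan-2-yloxy)silyl]methyl}magnesium chloride | CC(C)O[Si](C)(C)C[Mg]Cl | intermediate
5 | (5S)-5-{[dimethyl(propan-2-yloxy)silyl]methyl}-4,4-dimethylcyclohex-2-en-1-one | O=C1C=CC(C)(C)[C@@H](C[Si](C)(C)OC(C)C)C1 | intermediate
6 | (5S)-5-(hydroxymethyl)-4,4-dimethylcyclohex-2-en-1-one | O=C1C=CC(C)(C)[C@@H](CO)C1 | intermediate
7 | (5S)-5-({[tert-butyl(diphenyl)silyl]oxy}methyl)-4,4-dimethylcyclohex-2-en-1-one | O=C1C=CC(C)(C)[C@@H](CO[Si](c2ccccc2)(c2ccccc2)C(C)(C)C)C1 | intermediate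
8 | (5S,6R)-5-({[tert-butyl(diphenyl)silyl]oxy}methyl)-6-(hydroxymethyl)-4,4-dimethylcyclohex-2-en-1-one (trans) | O=C1C=CC(C)(C)[C@@H](CO[Si](c2ccccc2)(c2ccccc2)C(C)(C)C)[C@@H]1CO | intermediate
9 | (5S,6R)-5-({[tert-butyl(diphenyl)silyl]oxy}methyl)-4,4-dimethyl-6-{[(triethylsilyl)oxy]methyl}cyclohex-2-en-1-one | O=C1C=CC(C)(C)[C@@H](CO[Si](c2ccccc2)(c2ccccc2)C(C)(C)C)[C@@H]1CO[Si](CC)(CC)CC | intermediate
10 | ethyl 2-(ethoxymethylidene)-3-oxobutanoate (E/Z mixture) | CCOC=C(C(C)=O)C(=O)OCC | starting material
11 | ethyl 2-acetyl-3-[(1S,6R)-6-({[tert-butyl(diphenyl)silyl]oxy}methyl)-5,5-dimethyl-2-oxo-1-{[(triethylsilyl)oxy]methyl}cyclohex-3-en-1-yl]prop-2-enoate | O=C1C=CC(C)(C)[C@@H](CO[Si](c2ccccc2)(c2ccccc2)C(C)(C)C)[C@]1(CO[Si](CC)(CC)CC)C=C(C(C)=O)C(=O)OCC | intermediate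
12 | ethyl 2-acetyl-3-[(1S,6R)-6-({[tert-butyl(diphenyl)silyl]oxy}methyl)-1-(hydroxymethyl)-5,5-dimethyl-2-oxocyclohex-3-en-1-yl]prop-2-enoate | O=C1C=CC(C)(C)[C@@H](CO[Si](c2ccccc2)(c2ccccc2)C(C)(C)C)[C@]1(CO)C=C(C(C)=O)C(=O)OCC | intermediate
13 | (6S,11R)-4-acetyl-11-({[tert-butyl(diphenyl)silyl]oxy}methyl)-10,10-dimethyl-2-oxaspiro[5.5]undeca-4,8-diene-3,7-dione | CC(=O)C1=C[C@]2(COC1=O)C(=O)C=CC(C)(C)[C@H]2CO[Si](c1ccccc1)(c1ccccc1)C(C)(C)C | intermediate
14 | 2-[(trimethylsilyl)methyl]prop-2-en-1-yl acetate | CC(=O)OCC(=C)C[Si](C)(C)C | starting material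
15 | (5R,8S,9S,10S)-methylenecyclopentane-fused spirolactone: δ-lactone (C7, O, C20, C10, C9, C8) spiro at C10 to ring A (1-oxo-2-ene, 4,4-dimethyl, C5 CH2OSitBuPh2) and cis-fused at C8–C9 to the ring C8–C14H2–C13(=C12H2)–C11H2–C9; acetyl on C8 | CC(=O)[C@]12CC(=C)C[C@H]1[C@]1(COC2=O)C(=O)C=CC(C)(C)[C@H]1CO[Si](c1ccccc1)(c1ccccc1)C(C)(C)C | intermediate
16 | (5R,8S,9S,10S)-8-acetyl ring C ketone: as 15 but with the six-membered ring C8–C14H2–C13(=O)–C12H2–C11H2–C9 | CC(=O)[C@]12CC(=O)CC[C@H]1[C@]1(COC2=O)C(=O)C=CC(C)(C)[C@H]1CO[Si](c1ccccc1)(c1ccccc1)C(C)(C)C | intermediate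
17 | (5R,8S,9S,10S,13S)-13-hydroxy-1,15-dioxo-17-nor-6,7-secokaur-2-en-7,20-olide 6-O-tert-butyldiphenylsilyl ether | C1C(=O)[C@]23C[C@@]1(O)CC[C@H]2[C@]1(COC3=O)C(=O)C=CC(C)(C)[C@H]1CO[Si](c1ccccc1)(c1ccccc1)C(C)(C)C | intermediate
18 | (5R,8S,9S,10S,13S)-13-hydroxy-1,15-dioxo-6,7-secokaura-2,16-dien-7,20-olide 6-O-tert-butyldiphenylsilyl ether | C=C1C(=O)[C@]23C[C@@]1(O)CC[C@H]2[C@]1(COC3=O)C(=O)C=CC(C)(C)[C@H]1CO[Si](c1ccccc1)(c1ccccc1)C(C)(C)C | intermediate
19 | (5R,8S,9S,10S,13S,16R)-13-hydroxy-1,15-dioxo-6,7-secokaur-2-en-7,20-olide 6-O-tert-butyldiphenylsilyl ether | C[C@H]1C(=O)[C@]23C[C@@]1(O)CC[C@H]2[C@]1(COC3=O)C(=O)C=CC(C)(C)[C@H]1CO[Si](c1ccccc1)(c1ccccc1)C(C)(C)C | intermediate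
20 | (5R,8S,9S,10S,13S,16R)-6,13-dihydroxy-1,15-dioxo-6,7-secokaur-2-en-7,20-olide | C[C@H]1C(=O)[C@]23C[C@@]1(O)CC[C@H]2[C@]1(COC3=O)C(=O)C=CC(C)(C)[C@H]1CO | target

**Step count and risks**

Total step count: 12. Longest linear sequence: 12 steps (1 → 20); 3, 10 and 14 are purchased and enter in steps 2, 6 and 7.

Steps most likely to fail:

1. Step 8: the 1,2-shift may take the wrong course, with C14 migrating in place of C11, or the oxythallation adduct may be solvolysed without migration. Fallback: set out from 15 and cleave the electron-rich exocyclic alkene by ozonolysis (O3, CH2Cl2–MeOH, −78 °C; Me2S), which should spare the electron-poor ring A enone and give the cyclopentanone F1. Homologation of F1 with Me3SiCHN2 under Sc(OTf)3 catalysis (CH2Cl2, −78 °C) should insert the diazo carbon on the less hindered C11 side to give the C12-silylated ketone F2, and protodesilylation (dilute HCl, THF) comes back to the route at 16.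

2. Step 7: addition of the palladium–trimethylenemethane zwitterion at the neopentylic C9 may be slow, so that 14 is consumed by protodesilylation and oligomerization, or facial discrimination may erode. Fallback: set out from 13 and carry out a Hosomi–Sakurai conjugate addition of 2-(chloromethyl)-3-(trimethylsilyl)prop-1-ene (TiCl4, CH2Cl2, −78 °C) to give the allylic chloride F3. Treatment with K2CO3 in MeCN should then close the five-membered ring by C-alkylation of the β-keto lactone, cis by ring size, and comes back to the route at 15.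

3. Step 6: the congested tetrasubstituted enolate may lose silyloxide by β-elimination or react at oxygen instead of at C10. Fallback: set out from 9 and form the silyl dienol ether F4 without a free enolate (Me3SiOTf, Et3N, CH2Cl2, 0 °C). A Mukaiyama-type reaction with HC(OMe)3 (Me3SiOTf cat., CH2Cl2, −78 °C) should give the quaternary β-keto acetal F5, again anti to the C5 arm, and aqueous acid (1 M HCl, THF) should remove the triethylsilyl group and unmask the hydroxy aldehyde F6. Knoevenagel condensation of F6 with ethyl 3-oxobutanoate (piperidine, AcOH, PhMe, 60 °C) followed by lactonization in the same flask comes back to the route at 13.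

**Further compounds**

F1 | step 8 | (5R,8S,9S,10S)-cyclopentanone analogue of 15 (C13 ketone in the five-membered ring, C12 removed) | CC(=O)[C@]12CC(=O)C[C@H]1[C@]1(COC2=O)C(=O)C=CC(C)(C)[C@H]1CO[Si](c1ccccc1)(c1ccccc1)C(C)(C)C
F2 | step 8 | 12-(trimethylsilyl) derivative of 16 (C12 configuration undefined) | CC(=O)[C@]12CC(=O)C([Si](C)(C)C)C[C@H]1[C@]1(COC2=O)C(=O)C=CC(C)(C)[C@H]1CO[Si](c1ccccc1)(c1ccccc1)C(C)(C)C
F3 | step 7 | (5R,6S,11R)-4-acetyl-11-({[tert-butyl(diphenyl)silyl]oxy}methyl)-5-[2-(chloromethyl)prop-2-en-1-yl]-10,10-dimethyl-2-oxaspiro[5.5]undec-8-ene-3,7-dione (C4 epimers) | CC(=O)C1[C@@H](CC(=C)CCl)[C@]2(COC1=O)C(=O)C=CC(C)(C)[C@H]2CO[Si](c1ccccc1)(c1ccccc1)C(C)(C)C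
F4 | step 6 | tert-butyl{[(1R)-6,6-dimethyl-2-{[(triethylsilyl)oxy]methyl}-3-[(trimethylsilyl)oxy]cyclohexa-2,4-dien-1-yl]methoxy}diphenylsilane | C[Si](C)(C)OC1=C(CO[Si](CC)(CC)CC)[C@H](CO[Si](c2ccccc2)(c2ccccc2)C(C)(C)C)C(C)(C)C=C1
F5 | step 6 | (5R,6S)-5-({[tert-butyl(diphenyl)silyl]oxy}methyl)-6-(dimethoxymethyl)-4,4-dimethyl-6-{[(triethylsilyl)oxy]methyl}cyclohex-2-en-1-one | O=C1C=CC(C)(C)[C@@H](CO[Si](c2ccccc2)(c2ccccc2)C(C)(C)C)[C@]1(CO[Si](CC)(CC)CC)C(OC)OC
F6 | step 6 | (1S,6R)-6-({[tert-butyl(diphenyl)silyl]oxy}methyl)-1-(hydroxymethyl)-5,5-dimethyl-2-oxocyclohex-3-ene-1-carbaldehyde | O=C[C@]1(CO)C(=O)C=CC(C)(C)[C@H]1CO[Si](c1ccccc1)(c1ccccc1)C(C)(C)C
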